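(The runs were computed on assumed constants.)

Millimoles per litre of partner are the measure I reckon in here, since one earlier run can tell me what a given c(partner) is worth in target.

| flask | substrate | partner | remark | time |
|---|---|---|---|---|
| red | 18 mM | 1.5 equiv | run made earlier |  |
| summer | 16 mM | 1.50 equiv |  | 6.0 h |
| autumn | 30 mM | 4.50 equiv |  | 6.0 h |
| winter | 4.0 mM | 2.20 equiv |  | 6.0 h |
| dusk | 25 mM | 1.00 equiv |  | 6.0 h |
| midnight | 25 mM | 1.50 equiv |  | 6.0 h |

red run (percent of the substrate charged)

| time / min | target / % | substrate / % |
|---|---|---|
| 25.0 | 33 | 22 |
| 50.0 | 48 | 16 |
| 80.0 | 63 | 4 |
| 90.0 | 63 | 7 |
| 120 | 66 | 2 |

(readings scatter by 2 percentage points)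

- the earlier runs were read with a standard deviation of 2 percentage points
- a reading or a percentage of target counts all its forms, free or not

* all flasks from highest to lowest amount of target, in percent of the substrate charged, at 6.0 h (summer / autumn / winter / dusk / midnight)
* the amount of target, in percent of the substrate charged of the flask you put first, at 6.0 h
* the amount of target, in percent of the substrate charged of the flask you put last, at 6.0 h

In the red run, target reads 66% at 120 min, when substrate reads 2%, and it has not fallen from the 63% at 90.0 min. So a third of the substrate charged has gone elsewhere. I suppose substrate has two ways out: a loss with a first-order constant, which needs no partner, and the path to target with a second-order constant, whose rate carries c(partner). The two rates are then equal at one value of c(partner), the ratio of the two constants. The selectivity, the share of used substrate that becomes target, is c(partner) / (c(partner) + that value).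

To read the value from the red run, I note that it charges 27.0 mM of partner. If target takes partner one for one, the flask ends near 15.1 mM, so the mean is 21.1 mM. With the selectivity set to the plateau reading, this gives 10.8 mM. I call this the crossover concentration: the c(partner) at which substrate goes to target and to loss equally fast. It is a reading and carries the scatter of the readings.

I now take each flask as finished at 6.0 h and give it a mean c(partner), with the partner use in percent taken from the red run. Autumn has 125 mM, well above the crossover, so I expect 92.0%. Winter has 7.48 mM, which is less than the crossover, so I expect 40.8%. Between them I put midnight at 72.9%, then summer at 63.3%, a little more than dusk at 60.7%.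

The forecast has the same order, autumn > midnight > summer > dusk > winter, but its figures differ from mine: 90% for autumn and 45% for winter. Its ground is this: “I read the loss as a first-order side path competing with reaction with the partner”.

The flasks give autumn > midnight > summer > dusk > winter, with autumn at 79.1% and winter at 51.5%.

    substrate → intermediate A (k = 0.0151 min⁻¹)
    substrate + partner ⇌ intermediate B (K = 66.0 L mol⁻¹, k = 32.7 L mol⁻¹ min⁻¹)
    substrate + partner → target (k = 2.30 L mol⁻¹ min⁻¹)
    partner + intermediate A → intermediate C (k = 0.0873 L mol⁻¹ min⁻¹)
    partner + intermediate B → side product A (k = 0.0682 L mol⁻¹ min⁻¹)
    intermediate C → side product B (k = 0.00447 min⁻¹)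
    crystals ⇌ target, rate k7*(cs7 - [target]) while solid is left; crystals form when [target] > cs7 (solubility = 7.40 mM, k = 3.63 min⁻¹)

Autumn falls short of the 92.0% that the crossover concentration 10.8 mM promises, by 13 percentage points. The flask has something the number does not: intermediate B, which forms from substrate and partner and runs back to them. Without that backward run autumn gives 6.55%, so the backward run is the main reason for its 79.1%. Partner also carries intermediate B on to side product A, which stands at 16.0% in autumn; with that path struck out autumn reaches 94.3%, so this path is part of the reason for the shortfall. A neighbour of autumn with 11.0 equiv of partner is promised 96.7%, gives 63.4%, and holds side product A at 35.2%.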